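**Retrosynthetic overview**
1. Target ⇐ its penta-O-allyl ether; the last step removes five allyl groups with zerovalent palladium.
2. Penta-O-allyl ether ⇐ E-selective Horner–Wadsworth–Emmons union of an aryloxyacrylate aldehyde with the phosphonoacetate of allyl-protected methyl (R)-danshensu (forms the cinnamate C=C; the stereocentre comes from the chiral pool).
3. Aryloxyacrylate aldehyde ⇐ new phosphine-catalysed α-addition of the O–H of 3-hydroxy-4-allyloxybenzaldehyde to methyl 3-[3,4-bis(allyloxy)phenyl]propiolate (forms the vinyl C–O bond and the Z geometry in one step).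
4. Alkynoate and phenol ⇐ 3,4-dihydroxybenzaldehyde (bis- or mono-allylation, Corey–Fuchs homologation).
5. No ring is formed: the three benzene rings come intact from 3,4-dihydroxybenzaldehyde (two) and sodium (R)-danshensu (one).

Assumption: sodium (R)-danshensu and the reagents named on the reagent lines are bought; only substrates, intermediates and products carry numbers.

**Step 1**
Reactants: 1 3,4-dihydroxybenzaldehyde
Product: 2 3,4-bis(prop-2-enyloxy)benzaldehyde
Conditions: allyl bromide (2.5 equiv), K2CO3 (3 equiv), DMF, 60 °C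
Reagents that add atoms: allyl bromide (C=CCBr)
Why: Double Williamson etherification (SN2) of both phenoxides; the aldehyde is inert to K2CO3.

**Step 2**
Reactants: 2 3,4-bis(prop-2-enyloxy)benzaldehyde
Product: 3 4-(2,2-dibromoethenyl)-1,2-bis(prop-2-enyloxy)benzene
Conditions: CBr4 (2 equiv), PPh3 (4 equiv), CH2Cl2, 0 °C
Reagents that add atoms: carbon tetrabromide (BrC(Br)(Br)Br)
Why: Corey–Fuchs dibromoolefination: the ylide Ph3P=CBr2 formed from CBr4 and PPh3 converts the aldehyde into the 1,1-dibromoalkene in a Wittig reaction, and the allyl ethers are inert.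

**Step 3**
Reactants: 3 4-(2,2-dibromoethenyl)-1,2-bis(prop-2-enyloxy)benzene
Product: 5 methyl 3-[3,4-bis(prop-2-enyloxy)phenyl]prop-2-ynoate, via lithium arylacetylide 4 (not isolated)
Conditions: n-BuLi (2.1 equiv), THF, −78 °C; then ClCO2Me, −78 °C to rt
Reagents that add atoms: methyl chloroformate (COC(=O)Cl)
Why: Second stage of the Corey–Fuchs sequence: Li–Br exchange, Fritsch–Buttenberg–Wiechell rearrangement and deprotonation give the lithium acetylide, which methyl chloroformate C-acylates; at −78 °C the aryl allyl ethers are untouched.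

**Step 4**
Reactants: 1 3,4-dihydroxybenzaldehyde
Product: 6 3-hydroxy-4-(prop-2-enyloxy)benzaldehyde
Conditions: allyl bromide (1.05 equiv), NaHCO3 (1.5 equiv), NaI (0.2 equiv), DMF, 40 °C
Reagents that add atoms: allyl bromide (C=CCBr)
Why: Regioselective Williamson etherification: the 4-OH para to the formyl group is the more acidic phenol, so the weak base NaHCO3 forms and alkylates only that phenoxide and leaves the 3-OH free.

**Step 5**
Reactants: 5 methyl 3-[3,4-bis(prop-2-enyloxy)phenyl]prop-2-ynoate (1.2 equiv); 6 3-hydroxy-4-(prop-2-enyloxy)benzaldehyde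
Product: 7 methyl (2Z)-3-[3,4-bis(prop-2-enyloxy)phenyl]-2-[5-formyl-2-(prop-2-enyloxy)phenoxy]prop-2-enoate
Conditions: P(4-MeOC6H4)3 (20 mol %), AcOH (50 mol %), NaOAc (50 mol %), toluene, 100 °C
Reagents that add atoms: none
Why: Proposed new method: phosphine-catalysed α-selective hydro-aryloxylation of an electron-rich 3-arylpropiolate by a phenol O–H. The phosphine adds to C3 of 5 and the resulting C2 carbanion is protonated by the buffer or phenol, giving a β-phosphonio cinnamate whose electrophilic site is now C2; the phenoxide of 6 (pKa about 9, in the window of the known N–H pronucleophiles) adds there, and a buffer-mediated proton shift from C2 to C3 followed by E1cB loss of the phosphine gives the α-aryloxy cinnamate as the more stable Z isomer (aryl trans to CO2Me). The acetate buffer keeps free phenoxide low and so suppresses the ordinary oxa-Michael addition at C3; the closest known reaction type is the phosphine-catalysed α-umpolung addition of imide and sulfonamide N–H pronucleophiles to 2-alkynoates, together with the phosphine-catalysed γ-addition of phenols to allenoates.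

**Step 6**
Reactants: 8 sodium (2R)-3-(3,4-dihydroxyphenyl)-2-hydroxypropanoate (sodium (R)-danshensu)
Product: 9 methyl (2R)-3-(3,4-dihydroxyphenyl)-2-hydroxypropanoate
Conditions: HCl (1.25 M in MeOH, 1.5 equiv), MeOH, rt to 40 °C
Reagents that add atoms: methanol (CO)
Why: Fischer esterification in methanolic HCl; the (R) carbinol centre comes from the chiral pool and is not touched under acid.

**Step 7**
Reactants: 9 methyl (2R)-3-(3,4-dihydroxyphenyl)-2-hydroxypropanoate
Product: 10 methyl (2R)-3-[3,4-bis(prop-2-enyloxy)phenyl]-2-hydroxypropanoate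
Conditions: allyl bromide (2.3 equiv), K2CO3 (2.5 equiv), acetone, 50 °C, N2
Reagents that add atoms: allyl bromide (C=CCBr)
Why: Williamson etherification: K2CO3 deprotonates only the two phenols, so the secondary alcohol stays free and the (R) centre is not epimerised.

**Step 8**
Reactants: 10 methyl (2R)-3-[3,4-bis(prop-2-enyloxy)phenyl]-2-hydroxypropanoate
Product: 11 methyl (2R)-3-[3,4-bis(prop-2-enyloxy)phenyl]-2-{[2-(diethoxyphosphoryl)acetyl]oxy}propanoate
Conditions: (EtO)2P(O)CH2CO2H (1.2 equiv), DCC (1.3 equiv), 4-(dimethylamino)pyridine (0.1 equiv), CH2Cl2, 0 °C to rt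
Reagents that add atoms: 2-(diethoxyphosphoryl)acetic acid (CCOP(=O)(CC(=O)O)OCC)
Why: Steglich esterification: acylation takes place at the carbinol oxygen without breaking a bond to the stereocentre, so the (R) configuration is kept.

**Step 9**
Reactants: 7 methyl (2Z)-3-[3,4-bis(prop-2-enyloxy)phenyl]-2-[5-formyl-2-(prop-2-enyloxy)phenoxy]prop-2-enoate; 11 methyl (2R)-3-[3,4-bis(prop-2-enyloxy)phenyl]-2-{[2-(diethoxyphosphoryl)acetyl]oxy}propanoate
Product: 12 methyl (2R)-3-[3,4-bis(prop-2-enyloxy)phenyl]-2-{[(2E)-3-(3-{[(1Z)-1-[3,4-bis(prop-2-enyloxy)phenyl]-3-methoxy-3-oxoprop-1-en-2-yl]oxy}-4-(prop-2-enyloxy)phenyl)prop-2-enoyl]oxy}propanoate (penta-O-allyl ether of the target)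
Conditions: LiCl (1.5 equiv), iPr2NEt (1.3 equiv), MeCN, 0 °C to rt
Reagents that add atoms: none
Why: Horner–Wadsworth–Emmons olefination under Masamune–Roush conditions: the lithium-chelated phosphonate is deprotonated by the mild amine base and gives the (E)-cinnamate, while the weak base leaves the O-acyl lactate centre and the Z enol ether unchanged.

**Step 10**
Reactants: 12 penta-O-allyl ether of the target
Product: 13 methyl (2R)-3-(3,4-dihydroxyphenyl)-2-{[(2E)-3-(3-{[(1Z)-1-(3,4-dihydroxyphenyl)-3-methoxy-3-oxoprop-1-en-2-yl]oxy}-4-hydroxyphenyl)prop-2-enoyl]oxy}propanoate (CNP0178751.1)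
Conditions: Pd(PPh3)4 (10 mol %), morpholine (10 equiv), THF, rt, Ar
Reagents that add atoms: none
Why: Tsuji–Trost-type deallylation: zerovalent palladium ionises each aryl allyl ether to a π-allyl complex that morpholine captures, freeing all five phenols under near-neutral conditions that spare both methyl esters, the lactate ester, both alkenes and the (R) centre.

**Compound list**
1 | 3,4-dihydroxybenzaldehyde | O=Cc1ccc(O)c(O)c1 | starting material
2 | 3,4-bis(prop-2-enyloxy)benzaldehyde | O=Cc1ccc(OCC=C)c(OCC=C)c1 | intermediate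
3 | 4-(2,2-dibromoethenyl)-1,2-bis(prop-2-enyloxy)benzene | BrC(Br)=Cc1ccc(OCC=C)c(OCC=C)c1 | intermediate
4 | {[3,4-bis(prop-2-enyloxy)phenyl]ethynyl}lithium (lithium arylacetylide, not isolated) | [Li]C#Cc1ccc(OCC=C)c(OCC=C)c1 | intermediate
5 | methyl 3-[3,4-bis(prop-2-enyloxy)phenyl]prop-2-ynoate | COC(=O)C#Cc1ccc(OCC=C)c(OCC=C)c1 | intermediate
6 | 3-hydroxy-4-(prop-2-enyloxy)benzaldehyde | O=Cc1ccc(OCC=C)c(O)c1 | intermediate
7 | methyl (2Z)-3-[3,4-bis(prop-2-enyloxy)phenyl]-2-[5-formyl-2-(prop-2-enyloxy)phenoxy]prop-2-enoate | COC(=O)/C(=C/c1ccc(OCC=C)c(OCC=C)c1)Oc1cc(C=O)ccc1OCC=C | intermediate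
8 | sodium (2R)-3-(3,4-dihydroxyphenyl)-2-hydroxypropanoate | [Na+].[O-]C(=O)[C@H](O)Cc1ccc(O)c(O)c1 | starting material
9 | methyl (2R)-3-(3,4-dihydroxyphenyl)-2-hydroxypropanoate | COC(=O)[C@H](O)Cc1ccc(O)c(O)c1 | intermediate
10 | methyl (2R)-3-[3,4-bis(prop-2-enyloxy)phenyl]-2-hydroxypropanoate | COC(=O)[C@H](O)Cc1ccc(OCC=C)c(OCC=C)c1 | intermediate
11 | methyl (2R)-3-[3,4-bis(prop-2-enyloxy)phenyl]-2-{[2-(diethoxyphosphoryl)acetyl]oxy}propanoate | COC(=O)[C@H](OC(=O)CP(=O)(OCC)OCC)Cc1ccc(OCC=C)c(OCC=C)c1 | intermediate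
12 | methyl (2R)-3-[3,4-bis(prop-2-enyloxy)phenyl]-2-{[(2E)-3-(3-{[(1Z)-1-[3,4-bis(prop-2-enyloxy)phenyl]-3-methoxy-3-oxoprop-1-en-2-yl]oxy}-4-(prop-2-enyloxy)phenyl)prop-2-enoyl]oxy}propanoate | COC(=O)/C(=C/c1ccc(OCC=C)c(OCC=C)c1)Oc1cc(/C=C/C(=O)O[C@H](Cc2ccc(OCC=C)c(OCC=C)c2)C(=O)OC)ccc1OCC=C | intermediate
13 | methyl (2R)-3-(3,4-dihydroxyphenyl)-2-{[(2E)-3-(3-{[(1Z)-1-(3,4-dihydroxyphenyl)-3-methoxy-3-oxoprop-1-en-2-yl]oxy}-4-hydroxyphenyl)prop-2-enoyl]oxy}propanoate | COC(=O)/C(=C/c1ccc(O)c(O)c1)Oc1cc(/C=C/C(=O)O[C@H](Cc2ccc(O)c(O)c2)C(=O)OC)ccc1O | target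

**Totals**
Total step count: 10.
Longest linear sequence: 6 steps (1 → 2 → 3 → 5 → 7 → 12 → 13; steps 1, 2, 3, 5, 9, 10).

**Three steps most likely to fail**

Step 5 (the proposed new step). The risks are addition at C3 giving the β-aryloxy regioisomer, formation of the E isomer, and slow phosphine addition to the electron-rich alkynoate. The fallback uses known chemistry only. It sets out from phenol 6 and phosphonate 11 and comes back to the route at 12. Masamune–Roush olefination of 6 with 11 (LiCl, iPr2NEt, MeCN) gives the phenolic caffeate ester F1. Rh2(OAc)4-catalysed O–H insertion of methyl 2-diazo-2-(dimethoxyphosphoryl)acetate into its phenol (toluene, 80 °C) gives the α-aryloxy phosphonoacetate F2, as both epimers at the new carbon, which becomes sp2 in the next operation. Horner–Wadsworth–Emmons olefination of F2 with aldehyde 2 (LiCl, DBU, MeCN) gives 12, mainly as the Z enol ether; the minor E isomer is removed by chromatography. Steps 2, 3, 5 and 9 are then not needed.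

Step 9. The risks are sluggish olefination of the electron-rich aldehyde and base-induced epimerisation of the O-acyl lactate centre. The fallback sets out from aldehyde 7 and comes back at 12. Knoevenagel–Doebner condensation of 7 with malonic acid (pyridine, cat. piperidine, 80 °C) gives the arylidenemalonic acid F3, which loses CO2 in the flask to give the (E)-cinnamic acid F4. Steglich esterification of F4 with alcohol 10 (DCC, 4-(dimethylamino)pyridine, CH2Cl2) then gives 12 without any enolisable phosphonate on the lactate fragment.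

Step 10. The risks are incomplete removal of five allyl groups, oxidation of the free catechols in the presence of palladium, and amine attack on the esters. The fallback sets out from 12 and comes back at 13. Isomerisation of all five allyl ethers with H2-activated [Ir(cod)(PMePh2)2]PF6 (THF, rt) gives the penta-O-(E)-prop-1-enyl ether F5. Its simple enol ethers are then hydrolysed with 1 M HCl in acetone–water at 40 °C, under which the ester-conjugated aryloxyacrylate and the esters survive, giving 13.

**Further compounds**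
F1 | step 5 | phenolic caffeate ester, methyl (2R)-3-[3,4-bis(prop-2-enyloxy)phenyl]-2-({(2E)-3-[3-hydroxy-4-(prop-2-enyloxy)phenyl]prop-2-enoyl}oxy)propanoate | COC(=O)[C@H](OC(=O)/C=C/c1ccc(OCC=C)c(O)c1)Cc1ccc(OCC=C)c(OCC=C)c1
F2 | step 5 | α-aryloxy phosphonoacetate, methyl (2R)-3-[3,4-bis(prop-2-enyloxy)phenyl]-2-({(2E)-3-[3-[1-(dimethoxyphosphoryl)-2-methoxy-2-oxoethoxy]-4-(prop-2-enyloxy)phenyl]prop-2-enoyl}oxy)propanoate | COC(=O)[C@H](OC(=O)/C=C/c1ccc(OCC=C)c(OC(C(=O)OC)P(=O)(OC)OC)c1)Cc1ccc(OCC=C)c(OCC=C)c1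
F3 | step 9 | arylidenemalonic acid, 2-[(3-{[(1Z)-1-[3,4-bis(prop-2-enyloxy)phenyl]-3-methoxy-3-oxoprop-1-en-2-yl]oxy}-4-(prop-2-enyloxy)phenyl)methylidene]propanedioic acid | COC(=O)/C(=C/c1ccc(OCC=C)c(OCC=C)c1)Oc1cc(C=C(C(=O)O)C(=O)O)ccc1OCC=C
F4 | step 9 | (E)-cinnamic acid, (2E)-3-(3-{[(1Z)-1-[3,4-bis(prop-2-enyloxy)phenyl]-3-methoxy-3-oxoprop-1-en-2-yl]oxy}-4-(prop-2-enyloxy)phenyl)prop-2-enoic acid | COC(=O)/C(=C/c1ccc(OCC=C)c(OCC=C)c1)Oc1cc(/C=C/C(=O)O)ccc1OCC=C
F5 | step 10 | penta-O-(E)-prop-1-enyl ether, the analogue of 12 in which each prop-2-enyloxy group is an (E)-prop-1-enyloxy group | COC(=O)/C(=C/c1ccc(O/C=C/C)c(O/C=C/C)c1)Oc1cc(/C=C/C(=O)O[C@H](Cc2ccc(O/C=C/C)c(O/C=C/C)c2)C(=O)OC)ccc1O/C=C/C
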